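Compound numbers 1–18 are those of the compound list; ring atoms are numbered C1 (C–OMe), C2 (=CH), C3 (C=O), C4 (quaternary oxirane carbon), C5 (oxirane CH), C6 (CHOH), and "farnesyl" means (2E,6E)-3,7,11-trimethyldodeca-2,6,10-trien-1-yl, attached through C1′.

## The problem

Yanuthone X2 (18) is a 7-oxabicyclo[4.1.0]hept-3-en-2-one: a six-membered carbocycle whose C4–C5 bond is bridged by an oxirane and whose C4 carries the farnesyl chain. The chain is therefore joined at a fully substituted, oxygen-bearing sp3 carbon, a bond far easier to make while C4 is still sp2. The only stereocentres are C4, C5 and C6 (4R,5R,6S in this numbering), with all three C–O bonds on one face. C4 is the demanding one, C5 is tied to it by the oxirane and C6 can be set relative to both, but nothing in the molecule fixes the absolute sense, so one outside source of chirality is needed and may be temporary. The fragile groups are the vinylogous ester C1=C2–C3=O (acid), the epoxy ketone with its γ-hydroxyl at C6 (base: enolisation toward C6, oxirane opening, aromatisation) and the three trisubstituted chain alkenes (electrophilic oxidants, strong acid, E geometry). The enabling feature is that C1 and C4 are para-related and both oxygenated while the oxygens on C4, C5 and C6 are syn. That is the pattern left when a C1–C4 endoperoxide spanning a C5=C6 alkene is isomerised to the syn-bis-epoxide and its C1 epoxy ether half is opened to C6–OH and the C1=C2 enol ether. The C3 carbonyl can meanwhile be carried as a silyloxy stereocentre next to C4, which steers the oxygen and is erased by the last oxidation.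

## Retrosynthesis

**Oxidation level and protection (18 ⇒ 17 ⇒ 16 ⇒ 15 ⇒ 14).** No skeletal bond is cut. The C3 carbonyl is traced back to the silyl-protected carbinol of 14, and the C6 hydroxyl is covered as a 4-methoxybenzyl ether in 15–17. The neighbouring options are to oxidise a C3,C6-diol selectively, or to oxidise both and reduce C6 again. The first gambles on discrimination between two allylic alcohols and the second discards the C6 stereocentre; protection keeps it. 14 has neither enone nor epoxy ketone and so tolerates base and fluoride. The forward steps must be orthogonal and mild: basic etherification, buffered fluoride, a neutral oxidant and an oxidative, non-basic release of C6–OH.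

**Oxirane and carbinol from a peroxide (14 ⇒ 12 ⇒ 11).** The C5–O and C6–O bonds are cut and the two oxygens rejoined as the O–O bond of endoperoxide 11. On the way back, the enol ether and C6–OH of 14 fold into the C1–C6 epoxy ether of bis-epoxide 12. An external epoxidant for a C4=C5 alkene would have to ignore three chain alkenes and an enol ether, whereas the peroxide hands both oxygens over intramolecularly and syn. Two stereocentres (C5, C6) and both three-membered rings disappear. The forward reaction must cleave O–O without fragmentation and open the epoxy ether toward C2.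

**Key disconnection (11 ⇒ 10).** The C1–O and C4–O bonds are cut together; the retro-[4+2] releases dioxygen and the 1-methoxy-4-farnesyl diene 10. Making the quaternary C4–O bond by nucleophilic epoxidation of an enone, or by adding the chain to a C4 ketone, would need its own stereocontrol. Here C4–O is formed from a planar carbon in one suprafacial event together with C1–O. 10 is monocyclic with a single stereocentre (C3). The forward reaction must be face-selective (anti to the C3 silyloxy group), must prefer the diene to the chain alkenes and must run without acid.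

**Enol ether (10 ⇒ 9).** The C1=C6 π bond is traced to the dimethyl ketal 9 (retro-addition of methanol across C1=C6). 10 is a masked arene hydrate and should be made last, under aprotic amine-buffered conditions. O-methylation of a dienolate is the neighbouring option; it is strongly basic and ambiguous between C- and O-alkylation. 9 is robust and storable. The forward elimination must go toward C6, not C2.

**Chain attachment (9 ⇒ 7 + 8; 7 ⇒ 6 ⇒ 5).** The C4–C1′ bond is cut between the ring sp2 carbon and the allylic chain carbon. A vinylstannane with an allylic bromide is preferred to adding a farnesyl metal to the C4 ketone of 5, which gives a tertiary alcohol, needs a dehydration of uncertain direction and suffers α/γ ambiguity. The cut divides the molecule into a C6 ring piece and commercial bromide 8. Stannane 7 comes from enol triflate 6, and 6 from ketone 5 by kinetic enolisation away from the silyloxy carbon. The coupling must be linear with the 2E geometry retained.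

**The stereocentre (5 ⇒ 4 ⇒ 3 ⇒ 1 + 2).** The C3–O bond is cut, leading to the symmetric ketone 1 and nitrosobenzene 2. Catalytic enantioselective α-aminoxylation is preferred to a chiral-pool cyclitol or a two-stage enol-ether oxidation because it reaches 5 in three steps from an achiral commercial ketone. The forward sequence must give high enantioselectivity and cleave N–O and silylate without epimerising the centre α to the ketone.

## Roads not taken

**Alternative 1: Ferrier carbocyclisation.**
- **Cut and key step:** the C2–C3 bond of the carbocycle. The D-gluco-configured 5-enopyranoside A2 is hydrated at its exocyclic enol ether under catalysis by Hg(OCOCF3)2 (divalent mercury); the ring-opened mercurio ketone adds to the liberated aldehyde and gives cyclohexanone A1.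
- **Merits:** the absolute configuration at C5 and C6 comes from the carbohydrate, not from a facial selectivity. The carbocyclisation is dependable, and no peroxide or photochemistry is needed. In certainty of configuration this road is better than the chosen one.
- **Weak points:** A1 still lacks the two hard features. C4 is only a protected secondary carbinol, so it must be deprotected, oxidised and attacked by a farnesyl nucleophile on the correct face, next to a mesylate and with the α/γ ambiguity of allyl metals. The C1/C3 β-hydroxy ketone must become the vinylogous ester with the methyl on the C1 oxygen, a regiochemical problem for a 1,3-dione. Differentiating four sugar hydroxyls to reach A2 adds many steps, and mercury is used.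
- **Comparison:** the chosen plan sets against this a route of thirteen steps in which the chain is present before the quaternary C–O bond forms and the position of the methoxy group is fixed from the first compound. It pays with a selectivity-dependent oxygenation.

**Alternative 2: Farnesylbarium addition with oxirane closure.**
- **Cut and key step:** C4–C1′ and C5–O. The C1′ terminus of farnesylbarium chloride A5 adds to the carbonyl of the acyclic α-chloro ketone A4, and the alkoxide displaces the C5 chloride to give the acyclic epoxide A3.
- **Merits:** allylbarium reagents react at the α-terminus with retention of alkene geometry, which is what a farnesyl nucleophile must do. The chain-bearing quaternary oxirane is made directly, and no oxidant ever meets the chain. On chemoselectivity toward the chain alkenes this road is better than the chosen one.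
- **Weak points:** the facial selectivity at C4 is acyclic induction from a labile α-chloro stereocentre, with an α′-alkoxy group offering a competing chelation mode. A4 can enolise and epimerise. Above all, A3 spans only C3–C4–C5–C6–C1, so the carbocycle must still be closed by inserting C2 and forming two C–C bonds, and the vinylogous ester must still be built next to the epoxide.
- **Comparison:** the chosen plan has the carbocycle from the start and derives the C4/C5/C6 relationship from a cyclic, stereospecific oxygen transfer. In return it must control singlet oxygen in the presence of the chain.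

**Alternative 3: Reductive intramolecular Darzens closure.**
- **Cut and key step:** C4–C5 and C4–O. SmI2 (divalent samarium) cleaves the C–Br bond of the acyclic bromo chloro keto aldehyde A7; the chloro enolate adds to the tethered aldehyde and the alkoxide displaces chloride, giving the C6 silyl ether A6 of the target.
- **Merits:** carbocycle and oxirane close together, the full oxidation pattern is in place, and only a desilylation remains. In convergence and endgame economy this is the best of the four plans.
- **Weak points:** the load falls on A7, which combines an epimerisable α-silyloxy aldehyde, an enol ether that must have C6 and C3 cis across C1=C2 for cyclisation to be possible, and a gem-dihalo ketone to be installed without touching the chain alkenes. SmI2 may instead reduce the aldehyde or remove both halogens. The one stereo-determining event is addition to an α-silyloxy aldehyde. The reductive Darzens closure itself has no secure precedent on such a substrate.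
- **Comparison:** the chosen plan is longer after ring formation, but every step is a known reaction type and its stereochemistry follows from one controlling group.

Key step: step 8

Assumption: L-proline is taken to give the (2R)-aminoxy ketone 3, the sense generally found for six-membered ketones; with the opposite sense D-proline would be used.

## Route

Step 1
Reactants: 1 4,4-dimethoxycyclohexan-1-one; 2 nitrosobenzene
Product: 3 (2R)-4,4-dimethoxy-2-[(phenylamino)oxy]cyclohexan-1-one
Conditions: L-proline (20 mol%), DMF, 0 °C, 1 in excess, slow addition of 2
Reagents that add atoms: none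
Why: Proline-catalysed α-aminoxylation (O-selective nitroso aldol): the enamine of 1 attacks the nitroso oxygen, which is held by the carboxylic acid on one face, so one α-methylene is oxygenated and C3 is set as R; slow addition of 2 limits double aminoxylation.

Step 2
Reactants: 3 (2R)-4,4-dimethoxy-2-[(phenylamino)oxy]cyclohexan-1-one
Product: 4 (2R)-2-hydroxy-4,4-dimethoxycyclohexan-1-one
Conditions: H2 (1 atm), Pd/C (10 wt% Pd), EtOAc, rt
Reagents that add atoms: none
Why: Hydrogenolysis of the weak N–O bond under neutral conditions; ketone and ketal are inert and the α-stereocentre is not exposed to acid or base.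

Step 3
Reactants: 4 (2R)-2-hydroxy-4,4-dimethoxycyclohexan-1-one
Product: 5 (2R)-2-[(tert-butyldimethylsilyl)oxy]-4,4-dimethoxycyclohexan-1-one
Conditions: TBSCl, imidazole, DMF, 0 °C to rt
Reagents that add atoms: tert-butyldimethylsilyl chloride, CC(C)(C)[Si](C)(C)Cl
Why: Standard silylation of a secondary alcohol, done at once on crude 4 to forestall ketol dimerisation; the bulky silyl ether later directs the oxygenation and survives base, palladium and silyl triflate.

Step 4
Reactants: 5 (2R)-2-[(tert-butyldimethylsilyl)oxy]-4,4-dimethoxycyclohexan-1-one
Product: 6 (6R)-6-[(tert-butyldimethylsilyl)oxy]-4,4-dimethoxycyclohex-1-en-1-yl trifluoromethanesulfonate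
Conditions: KN(SiMe3)2, THF, −78 °C; then PhNTf2, −78 to 0 °C
Reagents that add atoms: N-phenylbis(trifluoromethanesulfonimide), O=S(=O)(N(c1ccccc1)S(=O)(=O)C(F)(F)F)C(F)(F)F
Why: Kinetic deprotonation takes the unhindered α′-methylene (C5), not the silyloxy-bearing C3–H, and O-triflation fixes the C4=C5 enol triflate; C3 is not touched.

Step 5
Reactants: 6 (6R)-6-[(tert-butyldimethylsilyl)oxy]-4,4-dimethoxycyclohex-1-en-1-yl trifluoromethanesulfonate
Product: 7 tert-butyl{[(1R)-5,5-dimethoxy-2-(trimethylstannyl)cyclohex-2-en-1-yl]oxy}dimethylsilane
Conditions: Me6Sn2, Pd(PPh3)4 (5 mol%), LiCl, THF, 60 °C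
Reagents that add atoms: hexamethylditin, C[Sn](C)(C)[Sn](C)(C)C
Why: Palladium-catalysed stannylation of an enol triflate (oxidative addition to zerovalent palladium, transmetalation with the ditin, reductive elimination); chloride assists turnover, and silyl ether and ketal are inert.

Step 6
Reactants: 7 tert-butyl{[(1R)-5,5-dimethoxy-2-(trimethylstannyl)cyclohex-2-en-1-yl]oxy}dimethylsilane; 8 (2E,6E)-farnesyl bromide
Product: 9 tert-butyl{[(1R)-5,5-dimethoxy-2-farnesylcyclohex-2-en-1-yl]oxy}dimethylsilane
Conditions: Pd2(dba)3 (2.5 mol%), P(2-furyl)3 (10 mol%), THF, 50 °C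
Reagents that add atoms: none
Why: Stille coupling of a vinylstannane with an allylic bromide through a π-allylpalladium intermediate; the C4–C1′ bond forms at the primary allyl terminus and the 2E geometry is kept, giving the skipped diene.

Step 7
Reactants: 9 tert-butyl{[(1R)-5,5-dimethoxy-2-farnesylcyclohex-2-en-1-yl]oxy}dimethylsilane
Product: 10 tert-butyl{[(1R)-5-methoxy-2-farnesylcyclohexa-2,4-dien-1-yl]oxy}dimethylsilane
Conditions: Me3SiOTf, i-Pr2NEt, CH2Cl2, −78 to −20 °C; NEt3 quench
Reagents that add atoms: none
Why: Silyl-triflate-induced ketal-to-enol-ether elimination: the ketal ionises to the C1 oxocarbenium ion and the amine removes the doubly activated allylic C6–H, giving the conjugated 1-methoxy diene in preference to the C1=C2 isomer; excess amine and low temperature protect the allylic silyl ether, and 10 is used at once.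

Step 8
Reactants: 10 tert-butyl{[(1R)-5-methoxy-2-farnesylcyclohexa-2,4-dien-1-yl]oxy}dimethylsilane
Product: 11 (1R,4R,7R)-7-[(tert-butyldimethylsilyl)oxy]-4-methoxy-1-farnesyl-2,3-dioxabicyclo[2.2.2]oct-5-ene
Conditions: O2, visible light, H2TPP (metal-free tetraphenylporphyrin, cat.), CH2Cl2, −78 °C, stopped at partial conversion
Reagents that add atoms: dioxygen, O=O
Why: Energy transfer from the excited porphyrin generates singlet oxygen, which adds across C1 and C4 of the ring-locked s-cis diene in a concerted suprafacial [4+2] cycloaddition, the reaction type by which cyclohexa-1,3-dienes such as α-terpinene give 2,3-dioxabicyclo[2.2.2]oct-5-enes. The one new ring, the six-membered 1,2-dioxane (C1–O–O–C4 bridging C5=C6), is closed by this cycloaddition with both C–O bonds formed on the same face in one event. The new stereocentres C1 and C4 are therefore cis to each other by necessity, and both are set by C3: the bulky silyloxy group on the sp3 carbon next to the C4 terminus shields its own face, so oxygen approaches anti to it. Three selectivities are needed. Facial selectivity rests on that shielding; chemoselectivity over the ene reaction of the three trisubstituted chain alkenes rests on the much higher electron density of the 1-methoxy diene, helped by −78 °C and by stopping early with recovery of 10; periselectivity against [2+2] addition at the enol ether or an ene reaction at C2–H rests on the cisoid geometry, which makes the [4+2] path the fastest. The medium is kept free of acid because 10 would otherwise lose silanol and aromatise. Neither bridgehead carries hydrogen, so 11 cannot undergo Kornblum–DeLaMare fragmentation and is passed on cold.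

Step 9
Reactants: 11 (1R,4R,7R)-7-[(tert-butyldimethylsilyl)oxy]-4-methoxy-1-farnesyl-2,3-dioxabicyclo[2.2.2]oct-5-ene
Product: 14 (1R,2R,5S,6R)-2-[(tert-butyldimethylsilyl)oxy]-4-methoxy-1-farnesyl-7-oxabicyclo[4.1.0]hept-3-en-5-ol, via syn-bis-epoxide 12 (not isolated), via C6 trimethylsilyl ether 13 (not isolated)
Conditions: Co(TPP) (5 mol%), CH2Cl2, −20 °C; then i-Pr2NEt, Me3SiOTf, −78 °C; then K2CO3, MeOH, 0 °C
Reagents that add atoms: none
Why: Co(TPP), the divalent cobalt tetraphenylporphyrin complex, cleaves the O–O bond by one-electron transfer, and each oxygen closes onto the neighbouring alkene carbon on the face it already occupies (the known endoperoxide to syn-bis-epoxide isomerisation), which sets C5 and C6 stereospecifically. Silyl triflate then ionises the acetal-like C1 epoxy ether, the amine removes C2–H (epoxide to allyl silyl ether isomerisation), and methanolysis of the trimethylsilyl ether frees C6–OH cis to the C4–C5 oxirane.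

Step 10
Reactants: 14 (1R,2R,5S,6R)-2-[(tert-butyldimethylsilyl)oxy]-4-methoxy-1-farnesyl-7-oxabicyclo[4.1.0]hept-3-en-5-ol
Product: 15 tert-butyl{[(1R,2R,5S,6R)-4-methoxy-5-[(4-methoxybenzyl)oxy]-1-farnesyl-7-oxabicyclo[4.1.0]hept-3-en-2-yl]oxy}dimethylsilane
Conditions: NaH, 4-methoxybenzyl chloride, Bu4NI (cat.), DMF, 0 °C to rt
Reagents that add atoms: 4-methoxybenzyl chloride, COc1ccc(CCl)cc1
Why: Williamson etherification; the C6 alkoxide is cis to the oxirane and cannot undergo Payne migration, the C3 silyl ether lies across the ring on the other face, and enol ether and epoxide are stable to base.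

Step 11
Reactants: 15 tert-butyl{[(1R,2R,5S,6R)-4-methoxy-5-[(4-methoxybenzyl)oxy]-1-farnesyl-7-oxabicyclo[4.1.0]hept-3-en-2-yl]oxy}dimethylsilane
Product: 16 (1S,2R,5S,6R)-4-methoxy-5-[(4-methoxybenzyl)oxy]-1-farnesyl-7-oxabicyclo[4.1.0]hept-3-en-2-ol
Conditions: Bu4NF, AcOH, THF, 0 °C to rt
Reagents that add atoms: none
Why: Fluoride cleavage of the silyl ether; acetic acid buffering keeps the C3 oxygen protonated, so the trans-disposed oxirane is not opened by Payne rearrangement, and the medium stays too mild to ionise the enol ether (the C1 descriptor changes only because of the ranking rules; no centre is altered).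

Step 12
Reactants: 16 (1S,2R,5S,6R)-4-methoxy-5-[(4-methoxybenzyl)oxy]-1-farnesyl-7-oxabicyclo[4.1.0]hept-3-en-2-ol
Product: 17 (1R,5S,6R)-4-methoxy-5-[(4-methoxybenzyl)oxy]-1-farnesyl-7-oxabicyclo[4.1.0]hept-3-en-2-one
Conditions: Dess–Martin periodinane, NaHCO3, CH2Cl2, 0 °C to rt
Reagents that add atoms: none
Why: Dess–Martin oxidation of the hindered allylic carbinol under bicarbonate buffering gives the vinylogous ester and removes the auxiliary C3 stereocentre; chain alkenes, oxirane and benzyl ether are untouched.

Step 13
Reactants: 17 (1R,5S,6R)-4-methoxy-5-[(4-methoxybenzyl)oxy]-1-farnesyl-7-oxabicyclo[4.1.0]hept-3-en-2-one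
Product: 18 yanuthone X2, (1R,5S,6R)-5-hydroxy-4-methoxy-1-farnesyl-7-oxabicyclo[4.1.0]hept-3-en-2-one
Conditions: DDQ, CH2Cl2/pH 7 phosphate buffer, 0 °C
Reagents that add atoms: none
Why: Oxidative cleavage of the 4-methoxybenzyl ether (benzylic hydride abstraction, hydrolysis of the oxocarbenium ion) frees C6–OH without base, which the epoxy enone would not tolerate, and without strong acid; the enone is electron-poor and the isolated chain alkenes react far more slowly with the quinone.

## Compound list

1 | 4,4-dimethoxycyclohexan-1-one | COC1(OC)CCC(=O)CC1 | starting material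
2 | nitrosobenzene | O=Nc1ccccc1 | starting material
3 | (2R)-4,4-dimethoxy-2-[(phenylamino)oxy]cyclohexan-1-one | O=C1[C@H](ONc2ccccc2)CC(OC)(OC)CC1 | intermediate
4 | (2R)-2-hydroxy-4,4-dimethoxycyclohexan-1-one | O=C1[C@H](O)CC(OC)(OC)CC1 | intermediate
5 | (2R)-2-[(tert-butyldimethylsilyl)oxy]-4,4-dimethoxycyclohexan-1-one | O=C1[C@H](O[Si](C)(C)C(C)(C)C)CC(OC)(OC)CC1 | intermediate
6 | (6R)-6-[(tert-butyldimethylsilyl)oxy]-4,4-dimethoxycyclohex-1-en-1-yl trifluoromethanesulfonate | O=S(=O)(OC1=CCC(OC)(OC)C[C@H]1O[Si](C)(C)C(C)(C)C)C(F)(F)F | intermediate
7 | tert-butyl{[(1R)-5,5-dimethoxy-2-(trimethylstannyl)cyclohex-2-en-1-yl]oxy}dimethylsilane | C[Sn](C)(C)C1=CCC(OC)(OC)C[C@H]1O[Si](C)(C)C(C)(C)C | intermediate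
8 | (2E,6E)-farnesyl bromide, (2E,6E)-1-bromo-3,7,11-trimethyldodeca-2,6,10-triene | BrC/C=C(\C)CC/C=C(\C)CCC=C(C)C | starting material
9 | tert-butyl{[(1R)-5,5-dimethoxy-2-farnesylcyclohex-2-en-1-yl]oxy}dimethylsilane | COC1(OC)CC=C(C/C=C(\C)CC/C=C(\C)CCC=C(C)C)[C@H](O[Si](C)(C)C(C)(C)C)C1 | intermediate
10 | tert-butyl{[(1R)-5-methoxy-2-farnesylcyclohexa-2,4-dien-1-yl]oxy}dimethylsilane (diene C1=C6–C5=C4, silyloxy at C3) | COC1=CC=C(C/C=C(\C)CC/C=C(\C)CCC=C(C)C)[C@H](O[Si](C)(C)C(C)(C)C)C1 | intermediate
11 | (1R,4R,7R)-7-[(tert-butyldimethylsilyl)oxy]-4-methoxy-1-farnesyl-2,3-dioxabicyclo[2.2.2]oct-5-ene (peroxide bridge C1–C4 anti to the C3 silyloxy group) | CO[C@@]12C=C[C@@](C/C=C(\C)CC/C=C(\C)CCC=C(C)C)(OO1)[C@H](O[Si](C)(C)C(C)(C)C)C2 | intermediate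
12 | syn-bis-epoxide, not isolated: C1–C6 epoxy ether (OMe on C1) and C4–C5 oxirane (farnesyl on C4), both oxirane oxygens on the face opposite the C3 silyloxy group | CO[C@@]12C[C@@H](O[Si](C)(C)C(C)(C)C)[C@]3(C/C=C(\C)CC/C=C(\C)CCC=C(C)C)O[C@@H]3[C@@H]1O2 | intermediate
13 | C6 trimethylsilyl ether, not isolated: tert-butyl{[(1R,2R,5S,6R)-4-methoxy-5-[(trimethylsilyl)oxy]-1-farnesyl-7-oxabicyclo[4.1.0]hept-3-en-2-yl]oxy}dimethylsilane | COC1=C[C@@H](O[Si](C)(C)C(C)(C)C)[C@]2(C/C=C(\C)CC/C=C(\C)CCC=C(C)C)O[C@@H]2[C@@H]1O[Si](C)(C)C | intermediate
14 | (1R,2R,5S,6R)-2-[(tert-butyldimethylsilyl)oxy]-4-methoxy-1-farnesyl-7-oxabicyclo[4.1.0]hept-3-en-5-ol (C6–OH cis to the oxirane, C3 silyloxy trans) | COC1=C[C@@H](O[Si](C)(C)C(C)(C)C)[C@]2(C/C=C(\C)CC/C=C(\C)CCC=C(C)C)O[C@@H]2[C@@H]1O | intermediate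
15 | tert-butyl{[(1R,2R,5S,6R)-4-methoxy-5-[(4-methoxybenzyl)oxy]-1-farnesyl-7-oxabicyclo[4.1.0]hept-3-en-2-yl]oxy}dimethylsilane | COC1=C[C@@H](O[Si](C)(C)C(C)(C)C)[C@]2(C/C=C(\C)CC/C=C(\C)CCC=C(C)C)O[C@@H]2[C@@H]1OCc3ccc(OC)cc3 | intermediate
16 | (1S,2R,5S,6R)-4-methoxy-5-[(4-methoxybenzyl)oxy]-1-farnesyl-7-oxabicyclo[4.1.0]hept-3-en-2-ol | COC1=C[C@@H](O)[C@]2(C/C=C(\C)CC/C=C(\C)CCC=C(C)C)O[C@@H]2[C@@H]1OCc3ccc(OC)cc3 | intermediate
17 | (1R,5S,6R)-4-methoxy-5-[(4-methoxybenzyl)oxy]-1-farnesyl-7-oxabicyclo[4.1.0]hept-3-en-2-one | COC1=CC(=O)[C@]2(C/C=C(\C)CC/C=C(\C)CCC=C(C)C)O[C@@H]2[C@@H]1OCc3ccc(OC)cc3 | intermediate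
18 | yanuthone X2, (1R,5S,6R)-5-hydroxy-4-methoxy-1-[(2E,6E)-3,7,11-trimethyldodeca-2,6,10-trien-1-yl]-7-oxabicyclo[4.1.0]hept-3-en-2-one | COC1=CC(=O)[C@]2(C/C=C(\C)CC/C=C(\C)CCC=C(C)C)O[C@@H]2[C@@H]1O | target

## Step count and least certain steps

Total: 13 steps. Longest linear sequence: 13 steps, from ketone 1 (bromide 8 enters at step 6).

**Step 8 (key step).** The most likely failure is loss of chemoselectivity: singlet oxygen also undergoes the ene reaction with the three trisubstituted chain alkenes, the terminal isopropylidene first, and the rate advantage of the methoxy diene may be too small at useful conversion. Incomplete facial discrimination and acid-triggered aromatisation of the diene during irradiation are the lesser risks. Fallback, from 10 back to 11: replace the excited-state oxidant by electron-transfer oxygenation with ground-state dioxygen (catalytic (4-BrC6H4)3N SbCl6, 2,6-di-tert-butylpyridine, CH2Cl2, −78 °C). This is a radical-cation chain in which only the most easily oxidised π system, the methoxy diene, is activated, so no species capable of an ene reaction is present; the face is still chosen by the C3 silyloxy group. New compounds: none F0.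

**Step 9.** The most likely failure is fragmentation of the oxygen-centred radicals formed on O–O cleavage: β-scission at C4 would expel the allylic farnesyl radical, and scission at the peroxy-ketal carbon C1 would give an ester. A second risk is opening of the epoxy ether in the wrong sense (toward C6–H, or hydride shift to a methoxy ketone).

**Step 7.** The most likely failure is ionisation of the allylic C3 silyl ether by the silyl triflate once the methoxy diene has formed, leading to loss of silanol and aromatisation. Elimination toward C2 is the second risk. Fallback, from 6 back to 10: run the same ketal-to-enol-ether elimination one stage earlier on 6 to give the dienyl triflate F1, in which the electron-withdrawing triflate on C4 disfavours ionisation at C3. Stannylate it (Me6Sn2, Pd(PPh3)4, LiCl) to the dienylstannane F2 and couple F2 with 8 as in step 6. The sensitive diene 10 is then first formed in a neutral medium and never meets a Lewis acid.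

**Step 6.** The most likely failure is slow transmetalation of the α-branched vinylstannane. That would leave the π-allylpalladium intermediate time for allylic transposition, erosion of the 2E geometry or homocoupling. Fallback, from 6 back to 9: Miyaura borylation of 6 (B2pin2, PdCl2(PPh3)2, PPh3, KOPh, toluene, 50 °C) to the vinyl pinacolboronate F3, then Suzuki–Miyaura coupling of F3 with 8 (Pd(PPh3)4, K3PO4, THF/H2O). The base-activated boronate transmetalates faster, and the route is free of tin at this stage.

## Further compounds

F0 | step 8 | none | none
F1 | step 7 | dienyl triflate, (6R)-6-[(tert-butyldimethylsilyl)oxy]-4-methoxycyclohexa-1,3-dien-1-yl trifluoromethanesulfonate | COC1=CC=C(OS(=O)(=O)C(F)(F)F)[C@H](O[Si](C)(C)C(C)(C)C)C1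
F2 | step 7 | dienylstannane, tert-butyl{[(1R)-5-methoxy-2-(trimethylstannyl)cyclohexa-2,4-dien-1-yl]oxy}dimethylsilane | COC1=CC=C([Sn](C)(C)C)[C@H](O[Si](C)(C)C(C)(C)C)C1
F3 | step 6 | vinyl pinacolboronate, tert-butyl{[(1R)-5,5-dimethoxy-2-(4,4,5,5-tetramethyl-1,3,2-dioxaborolan-2-yl)cyclohex-2-en-1-yl]oxy}dimethylsilane | CC1(C)OB(OC1(C)C)C2=CCC(OC)(OC)C[C@H]2O[Si](C)(C)C(C)(C)C
A1 | alternative 1 | cyclohexanone with C1 ketone, C3 carbinol, C4 4-methoxybenzyl ether, C5 mesylate and C6 tert-butyldimethylsilyl ether | O=C1C[C@H](O)[C@H](OCc2ccc(OC)cc2)[C@@H](OS(C)(=O)=O)[C@@H]1O[Si](C)(C)C(C)(C)C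
A2 | alternative 1 | methyl 6-deoxy-3-O-mesyl-2-O-(4-methoxybenzyl)-4-O-(tert-butyldimethylsilyl)-D-xylo-hex-5-enopyranoside | COC1OC(=C)[C@@H](O[Si](C)(C)C(C)(C)C)[C@H](OS(C)(=O)=O)[C@H]1OCc2ccc(OC)cc2
A3 | alternative 2 | acyclic C4-farnesyl C4–C5 epoxide with C3 4-methoxybenzyl ether and C6, C1 tert-butyldimethylsilyl ethers | COc1ccc(COC[C@]2(C/C=C(\C)CC/C=C(\C)CCC=C(C)C)O[C@@H]2[C@@H](CO[Si](C)(C)C(C)(C)C)O[Si](C)(C)C(C)(C)C)cc1
A4 | alternative 2 | 3-chloro-4,5-bis[(tert-butyldimethylsilyl)oxy]-1-[(4-methoxybenzyl)oxy]pentan-2-one (C3 to C1 of the target, chloride at C5) | COc1ccc(COCC(=O)[C@@H](Cl)[C@@H](CO[Si](C)(C)C(C)(C)C)O[Si](C)(C)C(C)(C)C)cc1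
A5 | alternative 2 | (2E,6E)-farnesylbarium chloride | Cl[Ba]C/C=C(\C)CC/C=C(\C)CCC=C(C)C
A6 | alternative 3 | yanuthone X2 C6 tert-butyldimethylsilyl ether | COC1=CC(=O)[C@]2(C/C=C(\C)CC/C=C(\C)CCC=C(C)C)O[C@@H]2[C@@H]1O[Si](C)(C)C(C)(C)C
A7 | alternative 3 | acyclic α′-bromo-α′-chloro β-methoxy enone with C5 aldehyde and C6 tert-butyldimethylsilyl ether, C6 and C3 cis across C1=C2 | O=C[C@H](O[Si](C)(C)C(C)(C)C)/C(OC)=C\C(=O)C(Br)(Cl)C/C=C(\C)CC/C=C(\C)CCC=C(C)C
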